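**Retrosynthetic overview**
1. The target comes from its 7,5'-di-O-benzyl ether. The last step is hydrogenolysis of both benzyl groups.
2. Ring C is opened at O1–C2 (cyclodehydration) to a 1,3-diketone. The diketone comes from an O-to-C aroyl shift (Baker–Venkataraman, makes C2–C3) in an o-aroyloxyacetophenone.
3. Key disconnection: the C8a–O1 bond of that aryl ester is cut back to a ring A ketone C–H and a ring B carboxylic acid O–H. The forward reaction is a new ketone-directed dehydrogenative C–H aroyloxylation. It joins the two fragments and installs the fourth oxygen of ring A.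
4. The ring A ketone comes from gallacetophenone (4-O-benzylation, then 2,3-di-O-methylation). The ring B acid comes from methyl 3-hydroxy-4,5-dimethoxybenzoate (O-benzylation, then saponification).
5. Ring order: rings A and B are bought as benzene rings. Ring C is the only ring made, and it closes in the last step but one.

Assumption: the target has no stereocentre, stereogenic axis or stereogenic double bond. It is achiral, so "single enantiomer" needs no action and the SMILES carry no stereo marks.

**Step 1**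
Reactants: 1 2',3',4'-trihydroxyacetophenone (gallacetophenone)
Product: 2 1-[4-(benzyloxy)-2,3-dihydroxyphenyl]ethanone
Conditions: BnBr (1.05 equiv), Li2CO3 (1.5 equiv), DMF, N2, 50 °C, 16 h
Reagents that add atoms: benzyl bromide BrCc1ccccc1
Why: Williamson etherification under acidity control: the 4-OH (para to the acetyl group) is the most acidic, the 2-OH is locked in a hydrogen bond to the carbonyl and the 3-OH is the least acidic, so the weak base Li2CO3 makes only the 4-phenoxide and one equivalent of BnBr caps it.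

**Step 2**
Reactants: 2 1-[4-(benzyloxy)-2,3-dihydroxyphenyl]ethanone
Product: 3 1-[4-(benzyloxy)-2,3-dimethoxyphenyl]ethanone
Conditions: MeI (4 equiv), K2CO3 (4 equiv), DMF, N2, 40 °C, 18 h
Reagents that add atoms: methyl iodide CI
Why: Double Williamson methylation: excess MeI and K2CO3 in DMF break the carbonyl chelate and cap both remaining phenols, while the benzyl ether and the ketone are inert.

**Step 3**
Reactants: 4 methyl 3-hydroxy-4,5-dimethoxybenzoate
Product: 5 methyl 3-(benzyloxy)-4,5-dimethoxybenzoate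
Conditions: BnBr (1.2 equiv), K2CO3 (2 equiv), DMF, 60 °C, 6 h
Reagents that add atoms: benzyl bromide BrCc1ccccc1
Why: Williamson etherification of the only free phenol, with the ester and the methyl ethers inert.

**Step 4**
Reactants: 5 methyl 3-(benzyloxy)-4,5-dimethoxybenzoate
Product: 6 3-(benzyloxy)-4,5-dimethoxybenzoic acid
Conditions: LiOH·H2O (3 equiv), THF/MeOH/H2O, 40 °C; then 1 M HCl
Reagents that add atoms: lithium hydroxide [Li+].[OH-]
Why: Saponification (acyl–oxygen cleavage by hydroxide) of an unhindered methyl benzoate; all ethers are inert and acidification precipitates the acid.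

**Step 5**
Reactants: 3 1-[4-(benzyloxy)-2,3-dimethoxyphenyl]ethanone; 6 3-(benzyloxy)-4,5-dimethoxybenzoic acid (1.5 equiv)
Product: 7 2-acetyl-5-(benzyloxy)-3,4-dimethoxyphenyl 3-(benzyloxy)-4,5-dimethoxybenzoate
Conditions: [RuCl2(p-cymene)]2 (5 mol%), AgSbF6 (20 mol%), (NH4)2S2O8 (2.0 equiv), 1,2-dichloroethane, sealed tube, 100 °C, 24 h
Reagents that add atoms: none
Why: Proposed new method: AgSbF6 strips chloride from [RuCl2(p-cymene)]2 so that the carboxylate of 6 binds a cationic divalent ruthenium centre, the acetyl oxygen of 3 (turned toward C6–H by dipole repulsion from the 2-OMe) steers carboxylate-assisted C–H ruthenation to the only free ortho position to give a five-membered ruthenacycle, (NH4)2S2O8 oxidises it to tetravalent ruthenium, and C–O reductive elimination with the bound aroate releases 7, which has no ortho C–H left on ring A and so cannot react twice; the closest known reaction types are the ruthenium-catalysed ortho C–H benzoxylation of anilides and benzamides by aromatic acids and the ketone-directed ruthenium- or palladium-catalysed C–H hydroxylation that runs through aryl trifluoroacetates, whereas transfer of a whole aroate fragment to a weakly coordinating aryl methyl ketone has not been shown.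

**Step 6**
Reactants: 7 2-acetyl-5-(benzyloxy)-3,4-dimethoxyphenyl 3-(benzyloxy)-4,5-dimethoxybenzoate
Product: 8 1-[4-(benzyloxy)-6-hydroxy-2,3-dimethoxyphenyl]-3-[3-(benzyloxy)-4,5-dimethoxyphenyl]propane-1,3-dione
Conditions: powdered KOH (3 equiv), dry pyridine, 50 °C, 2 h; then cold 1 M HCl
Reagents that add atoms: none
Why: Baker–Venkataraman rearrangement: the methyl ketone enolate attacks the neighbouring aroate carbonyl through a six-membered transition state and the tetrahedral intermediate collapses to the stabilised diketonate and phenoxide, which makes the C2–C3 bond.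

**Step 7**
Reactants: 8 1-[4-(benzyloxy)-6-hydroxy-2,3-dimethoxyphenyl]-3-[3-(benzyloxy)-4,5-dimethoxyphenyl]propane-1,3-dione
Product: 9 7-(benzyloxy)-2-[3-(benzyloxy)-4,5-dimethoxyphenyl]-5,6-dimethoxy-4H-chromen-4-one
Conditions: p-TsOH·H2O (0.2 equiv), toluene, 90 °C, 2 h
Reagents that add atoms: none
Why: Acid-catalysed cyclodehydration: the phenol adds to the carbonyl next to ring B, loss of water gives the 4-pyranone (ring C), catalytic sulfonic acid spares benzyl and methyl ethers, and acetophenone C2-OMe, C3-OMe, C4-OBn and C5-H become flavone C5, C6, C7 and C8.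

**Step 8**
Reactants: 9 7-(benzyloxy)-2-[3-(benzyloxy)-4,5-dimethoxyphenyl]-5,6-dimethoxy-4H-chromen-4-one
Product: 10 7-hydroxy-2-(3-hydroxy-4,5-dimethoxyphenyl)-5,6-dimethoxy-4H-chromen-4-one (7,5'-dihydroxy-5,6,3',4'-tetramethoxyflavone)
Conditions: H2 (1 atm), Pd/C (10 wt%), THF/MeOH 1:1, rt, 3 h
Reagents that add atoms: none
Why: Catalytic hydrogenolysis of aryl benzyl ethers is much faster than reduction of the conjugated pyranone C2=C3 bond and leaves the four methyl ethers untouched, so both phenols are freed at once.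

**Compound list**
1 | 2',3',4'-trihydroxyacetophenone (gallacetophenone) | CC(=O)c1ccc(O)c(O)c1O | starting material
2 | 1-[4-(benzyloxy)-2,3-dihydroxyphenyl]ethanone | CC(=O)c1ccc(OCc2ccccc2)c(O)c1O | intermediate
3 | 1-[4-(benzyloxy)-2,3-dimethoxyphenyl]ethanone | CC(=O)c1ccc(OCc2ccccc2)c(OC)c1OC | intermediate
4 | methyl 3-hydroxy-4,5-dimethoxybenzoate | COC(=O)c1cc(O)c(OC)c(OC)c1 | starting material
5 | methyl 3-(benzyloxy)-4,5-dimethoxybenzoate | COC(=O)c1cc(OCc2ccccc2)c(OC)c(OC)c1 | intermediate
6 | 3-(benzyloxy)-4,5-dimethoxybenzoic acid | OC(=O)c1cc(OCc2ccccc2)c(OC)c(OC)c1 | intermediate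
7 | 2-acetyl-5-(benzyloxy)-3,4-dimethoxyphenyl 3-(benzyloxy)-4,5-dimethoxybenzoate | CC(=O)c1c(OC(=O)c2cc(OC)c(OC)c(OCc3ccccc3)c2)cc(OCc2ccccc2)c(OC)c1OC | intermediate
8 | 1-[4-(benzyloxy)-6-hydroxy-2,3-dimethoxyphenyl]-3-[3-(benzyloxy)-4,5-dimethoxyphenyl]propane-1,3-dione (drawn as the diketo form) | COc1cc(C(=O)CC(=O)c2c(O)cc(OCc3ccccc3)c(OC)c2OC)cc(OCc2ccccc2)c1OC | intermediate
9 | 7-(benzyloxy)-2-[3-(benzyloxy)-4,5-dimethoxyphenyl]-5,6-dimethoxy-4H-chromen-4-one | COc1cc(-c2cc(=O)c3c(OC)c(OC)c(OCc4ccccc4)cc3o2)cc(OCc2ccccc2)c1OC | intermediate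
10 | 7-hydroxy-2-(3-hydroxy-4,5-dimethoxyphenyl)-5,6-dimethoxy-4H-chromen-4-one | COc1cc(-c2cc(=O)c3c(OC)c(OC)c(O)cc3o2)cc(O)c1OC | target

**Totals**
- Total step count: 8.
- Longest linear sequence: 6 (steps 1, 2, 5, 6, 7, 8). The ring B branch, steps 3, 4, 5, 6, 7, 8, is equally long.

**The three steps most likely to fail**

**Risk 1, step 5 (the proposed new C–H aroyloxylation).**
- The ketone may bind ruthenium too weakly, or the carbonyl and the 2-OMe may form an unproductive O,O-chelate.
- The oxidant may attack the trialkoxyarene or the benzylic C–H bonds.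
- The carboxylate of 6 may direct C–H activation onto its own ring.

The fallback uses only known chemistry. It sets out from 6 and comes back at 7, and it replaces ketone 3 by a phenol that already carries the fourth oxygen.
- Commercial 2',4'-dihydroxy-6'-methoxyacetophenone F1 is benzylated at its non-chelated hydroxyl (BnBr, K2CO3, acetone, reflux). This gives 1-[4-(benzyloxy)-2-hydroxy-6-methoxyphenyl]ethanone F2.
- Elbs persulfate oxidation (K2S2O8, aqueous KOH/pyridine, rt) places oxygen para to the phenol. The product is potassium 3-acetyl-6-(benzyloxy)-4-hydroxy-2-methoxyphenyl sulfate F3.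
- Warm dilute HCl hydrolyses this sulfate to 1-[4-(benzyloxy)-3,6-dihydroxy-2-methoxyphenyl]ethanone F4.
- MeI (1.05 equiv) and K2CO3 in acetone methylate only the non-chelated hydroxyl. This gives 1-[4-(benzyloxy)-6-hydroxy-2,3-dimethoxyphenyl]ethanone F5.
- Steglich esterification of this phenol with 6 (EDC·HCl, DMAP, CH2Cl2) gives 7.

**Risk 2, step 1 (regioselective mono-benzylation).**
- Alkylation may spill over to O3, giving the 3,4-dibenzyl ether or mixtures.

The fallback sets out from 1 and comes back at 2. It swaps acidity control for a temporary protecting group, a masking already used for selective 4-O-methylation of 2,3,4-trihydroxyaryl carbonyl compounds.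
- Compound 1 is stirred with Na2B4O7·10H2O in water. This ties up the 2,3-diol as sodium 4-acetyl-2,2,7-trihydroxy-1,3,2-benzodioxaborol-2-uide F6.
- BnBr with NaOH at pH 9–10 (water/acetone) alkylates the only free phenol. This gives sodium 4-acetyl-7-(benzyloxy)-2,2-dihydroxy-1,3,2-benzodioxaborol-2-uide F7.
- Acidification with HCl takes the borate off and gives 2.

**Risk 3, step 6 (Baker–Venkataraman rearrangement).**
- Hydroxide may cleave the crowded aryl ester back to phenol and acid faster than the hindered enolate attacks it.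

The fallback sets out from 7 and comes back at 9, bypassing 8 and step 7. It closes ring C by olefination instead of acyl transfer.
- Compound 7 is α-brominated (CuBr2, EtOAc/CHCl3, reflux). This gives 5-(benzyloxy)-2-(bromoacetyl)-3,4-dimethoxyphenyl 3-(benzyloxy)-4,5-dimethoxybenzoate F8.
- PPh3 in toluene gives {2-[4-(benzyloxy)-6-{[3-(benzyloxy)-4,5-dimethoxybenzoyl]oxy}-2,3-dimethoxyphenyl]-2-oxoethyl}triphenylphosphonium bromide F9.
- Aqueous Na2CO3/CH2Cl2 frees 5-(benzyloxy)-3,4-dimethoxy-2-[(triphenylphosphoranylidene)acetyl]phenyl 3-(benzyloxy)-4,5-dimethoxybenzoate F10.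
- Heating this ylide in toluene brings about an intramolecular Wittig olefination of the ester carbonyl and gives 9.

**Further compounds**
F1 | step 5 | 2',4'-dihydroxy-6'-methoxyacetophenone (bought, entry point of the fallback) | CC(=O)c1c(O)cc(O)cc1OC
F2 | step 5 | 1-[4-(benzyloxy)-2-hydroxy-6-methoxyphenyl]ethanone | CC(=O)c1c(O)cc(OCc2ccccc2)cc1OC
F3 | step 5 | potassium 3-acetyl-6-(benzyloxy)-4-hydroxy-2-methoxyphenyl sulfate | CC(=O)c1c(O)cc(OCc2ccccc2)c(OS(=O)(=O)[O-])c1OC.[K+]
F4 | step 5 | 1-[4-(benzyloxy)-3,6-dihydroxy-2-methoxyphenyl]ethanone | CC(=O)c1c(O)cc(OCc2ccccc2)c(O)c1OC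
F5 | step 5 | 1-[4-(benzyloxy)-6-hydroxy-2,3-dimethoxyphenyl]ethanone | CC(=O)c1c(O)cc(OCc2ccccc2)c(OC)c1OC
F6 | step 1 | sodium 4-acetyl-2,2,7-trihydroxy-1,3,2-benzodioxaborol-2-uide | CC(=O)c1ccc(O)c2O[B-](O)(O)Oc12.[Na+]
F7 | step 1 | sodium 4-acetyl-7-(benzyloxy)-2,2-dihydroxy-1,3,2-benzodioxaborol-2-uide | CC(=O)c1ccc(OCc3ccccc3)c2O[B-](O)(O)Oc12.[Na+]
F8 | step 6 | 5-(benzyloxy)-2-(bromoacetyl)-3,4-dimethoxyphenyl 3-(benzyloxy)-4,5-dimethoxybenzoate | O=C(CBr)c1c(OC(=O)c2cc(OC)c(OC)c(OCc3ccccc3)c2)cc(OCc2ccccc2)c(OC)c1OC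
F9 | step 6 | {2-[4-(benzyloxy)-6-{[3-(benzyloxy)-4,5-dimethoxybenzoyl]oxy}-2,3-dimethoxyphenyl]-2-oxoethyl}triphenylphosphonium bromide | [Br-].O=C(C[P+](c1ccccc1)(c1ccccc1)c1ccccc1)c1c(OC(=O)c2cc(OC)c(OC)c(OCc3ccccc3)c2)cc(OCc2ccccc2)c(OC)c1OC
F10 | step 6 | 5-(benzyloxy)-3,4-dimethoxy-2-[(triphenylphosphoranylidene)acetyl]phenyl 3-(benzyloxy)-4,5-dimethoxybenzoate | O=C(C=P(c1ccccc1)(c1ccccc1)c1ccccc1)c1c(OC(=O)c2cc(OC)c(OC)c(OCc3ccccc3)c2)cc(OCc2ccccc2)c(OC)c1OC
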